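**Retrosynthetic overview**
1. Target acid 14 ← methyl ester 13 by a late SN2 O-demethylation.
2. The pyran ring, the C2 stereocentre and the whole dienyl side chain of 13 ← achiral keto-phenol 7 + (E)-dienylsilane 10, through a cyclic oxocarbenium ion paired with a chiral Brønsted-acid anion (metal-free).
3. 7 ← methyl orsellinate 1: hydroarylation of methyl vinyl ketone at C3, then bromination and Stille prenylation at C5.
4. 10 ← Suzuki coupling of (E)-(2-bromoethenyl)trimethylsilane 8 with the 2-methylpropenyl boronate 9.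
5. Ring order: the benzene ring is bought; the dihydropyran ring is the only ring formed (step 5).

**Assumptions**
- The target is the (2R)-chromane with a (1E)-diene: C2 carries O1, CH3 and the 4-methylpenta-1,3-dienyl group, with 5-OH, 6-CO2H, 7-CH3 and 8-prenyl on the arene.
- Compounds 1, 2, 4, 6, 8 and 9 are taken as catalogue chemicals.
- 3, 5 and 7 are drawn as open-chain ketones; each may equilibrate with a labile cyclic hemiketal, which does not change the chemistry.
- Whichever antipode of the catalyst gives the 2R product is used.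

**Step 1**
Reactants: 1 methyl 2,4-dihydroxy-6-methylbenzoate (methyl orsellinate); 2 but-3-en-2-one (methyl vinyl ketone)
Product: 3 methyl 2,4-dihydroxy-6-methyl-3-(3-oxobutyl)benzoate
Conditions: 2 (1.2 equiv), p-TsOH·H2O (10 mol %), HFIP, 25 °C
Reagents that add atoms: but-3-en-2-one (2), CC(=O)C=C
Why: Acid-promoted Friedel–Crafts-type conjugate addition (hydroarylation of the enone); the ring carbon flanked by both hydroxyls (C3) is the most nucleophilic position of orsellinates, and no stereocentre is formed.

**Step 2**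
Reactants: 3 methyl 2,4-dihydroxy-6-methyl-3-(3-oxobutyl)benzoate; 4 N-bromosuccinimide
Product: 5 methyl 5-bromo-2,4-dihydroxy-6-methyl-3-(3-oxobutyl)benzoate
Conditions: NBS (1.0 equiv), MeCN, 0 °C
Reagents that add atoms: N-bromosuccinimide (4), O=C1CCC(=O)N1Br
Why: Electrophilic aromatic bromination at the only remaining ring C–H, which is ortho and para to the two hydroxyls and reacts far faster than the ketone α-position.

**Step 3**
Reactants: 5 methyl 5-bromo-2,4-dihydroxy-6-methyl-3-(3-oxobutyl)benzoate; 6 tributyl(3-methylbut-2-en-1-yl)stannane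
Product: 7 methyl 2,4-dihydroxy-6-methyl-5-(3-methylbut-2-en-1-yl)-3-(3-oxobutyl)benzoate
Conditions: Bu3SnCH2CH=CMe2 (1.5 equiv), Pd(PPh3)4 (10 mol %), DMF, 100 °C
Reagents that add atoms: tributyl(3-methylbut-2-en-1-yl)stannane (6), CCCC[Sn](CCCC)(CCCC)CC=C(C)C
Why: Stille coupling (oxidative addition of the aryl bromide to zerovalent palladium, then linear prenyl transfer) under neutral conditions that leave the free phenols, ketone and ester alone.

**Step 4**
Reactants: 8 (E)-(2-bromoethenyl)trimethylsilane; 9 4,4,5,5-tetramethyl-2-(2-methylprop-1-en-1-yl)-1,3,2-dioxaborolane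
Product: 10 trimethyl[(1E)-4-methylpenta-1,3-dien-1-yl]silane
Conditions: Pd(dppf)Cl2 (3 mol %), K2CO3, THF/H2O, 60 °C
Reagents that add atoms: 4,4,5,5-tetramethyl-2-(2-methylprop-1-en-1-yl)-1,3,2-dioxaborolane (9), CC(C)=CB1OC(C)(C)C(C)(C)O1
Why: Suzuki–Miyaura coupling of a vinyl bromide proceeds with retention, so the E geometry of 8 is carried into the diene, and the C–Si bond is inert without fluoride.

**Step 5**
Reactants: 7 methyl 2,4-dihydroxy-6-methyl-5-(3-methylbut-2-en-1-yl)-3-(3-oxobutyl)benzoate; 10 trimethyl[(1E)-4-methylpenta-1,3-dien-1-yl]silane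
Product: 13 methyl (2R)-5-hydroxy-2,7-dimethyl-8-(3-methylbut-2-en-1-yl)-2-[(1E)-4-methylpenta-1,3-dien-1-yl]-3,4-dihydro-2H-chromene-6-carboxylate, via cyclic hemiketal 11 (not isolated), via oxocarbenium ion 12 (not isolated)
Conditions: IDPi (confined imidodiphosphorimidate Brønsted acid from two identical 3,3'-diaryl-BINOL units, N-triflyl groups; 5 mol %, antipode chosen for 13), 10 (2.5 equiv), 5 Å MS, toluene, −60 °C; Et3N quench
Reagents that add atoms: trimethyl[(1E)-4-methylpenta-1,3-dien-1-yl]silane (10), CC(C)=C/C=C/[Si](C)(C)C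
Why: Proposed new method: the chiral acid closes 7 through its free 4-OH (the 2-OH is locked in a hydrogen bond to the ester) to hemiketal 11 and ionises it to the planar oxocarbenium ion 12, held as a contact ion pair in the confined chiral anion; the dienylsilane attacks through its silicon-bearing carbon (ipso attack gives a β-silyl-stabilised allyl cation with a tertiary terminus, so its nucleophilicity should match allyltrimethylsilane) on the Si face of C2 (O1 > C3 > CH3), which sets the 2R centre, and loss of Me3Si+ to the departed hydroxide (Me3SiOH) restores the E-alkene with retention and frees the acid; the closest known reaction types are IDPi-catalysed enantioselective additions of silyl nucleophiles to cyclic oxocarbenium ions from lactol derivatives and Lewis-acid-mediated ipso-substitution of vinylsilanes by oxocarbenium ions, and what is new is a ketone-derived oxocarbenium ion (tetrasubstituted centre) combined with a dienylsilane as the carbon nucleophile.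

**Step 6**
Reactants: 13 methyl (2R)-5-hydroxy-2,7-dimethyl-8-(3-methylbut-2-en-1-yl)-2-[(1E)-4-methylpenta-1,3-dien-1-yl]-3,4-dihydro-2H-chromene-6-carboxylate
Product: 14 (2R)-5-hydroxy-2,7-dimethyl-8-(3-methylbut-2-en-1-yl)-2-[(1E)-4-methylpenta-1,3-dien-1-yl]-3,4-dihydro-2H-chromene-6-carboxylic acid
Conditions: n-PrSLi (4 equiv), HMPA, 25 °C; then 0.5 M HCl to pH 3, 0 °C
Reagents that add atoms: none
Why: SN2 O-demethylation by thiolate at the ester methyl group avoids attack at the hindered, hydrogen-bonded carbonyl; the non-acidic medium leaves the tertiary dienyl ether, the stereocentre and both alkene units untouched, and cold mild acidification avoids decarboxylation.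

**Compound list**
1 | methyl 2,4-dihydroxy-6-methylbenzoate (methyl orsellinate) | COC(=O)c1c(C)cc(O)cc1O | starting material
2 | but-3-en-2-one (methyl vinyl ketone) | CC(=O)C=C | starting material
3 | methyl 2,4-dihydroxy-6-methyl-3-(3-oxobutyl)benzoate | COC(=O)c1c(C)cc(O)c(CCC(C)=O)c1O | intermediate
4 | N-bromosuccinimide | O=C1CCC(=O)N1Br | starting material
5 | methyl 5-bromo-2,4-dihydroxy-6-methyl-3-(3-oxobutyl)benzoate | COC(=O)c1c(C)c(Br)c(O)c(CCC(C)=O)c1O | intermediate
6 | tributyl(3-methylbut-2-en-1-yl)stannane | CCCC[Sn](CCCC)(CCCC)CC=C(C)C | starting material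
7 | methyl 2,4-dihydroxy-6-methyl-5-(3-methylbut-2-en-1-yl)-3-(3-oxobutyl)benzoate | COC(=O)c1c(C)c(CC=C(C)C)c(O)c(CCC(C)=O)c1O | intermediate
8 | (E)-(2-bromoethenyl)trimethylsilane | C[Si](C)(C)/C=C/Br | starting material
9 | 4,4,5,5-tetramethyl-2-(2-methylprop-1-en-1-yl)-1,3,2-dioxaborolane | CC(C)=CB1OC(C)(C)C(C)(C)O1 | starting material
10 | trimethyl[(1E)-4-methylpenta-1,3-dien-1-yl]silane | CC(C)=C/C=C/[Si](C)(C)C | intermediate
11 | methyl 2,5-dihydroxy-2,7-dimethyl-8-(3-methylbut-2-en-1-yl)-3,4-dihydro-2H-chromene-6-carboxylate (cyclic hemiketal of 7, racemic and labile) | COC(=O)c1c(C)c(CC=C(C)C)c2OC(C)(O)CCc2c1O | intermediate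
12 | 5-hydroxy-6-(methoxycarbonyl)-2,7-dimethyl-8-(3-methylbut-2-en-1-yl)-3,4-dihydrochromenylium (oxocarbenium ion, O1=C2 double bond, paired with the catalyst anion) | COC(=O)c1c(C)c(CC=C(C)C)c2[O+]=C(C)CCc2c1O | intermediate
13 | methyl (2R)-5-hydroxy-2,7-dimethyl-8-(3-methylbut-2-en-1-yl)-2-[(1E)-4-methylpenta-1,3-dien-1-yl]-3,4-dihydro-2H-chromene-6-carboxylate | CC(C)=C/C=C/[C@@]1(C)CCc2c(O)c(C(=O)OC)c(C)c(CC=C(C)C)c2O1 | intermediate
14 | (2R)-5-hydroxy-2,7-dimethyl-8-(3-methylbut-2-en-1-yl)-2-[(1E)-4-methylpenta-1,3-dien-1-yl]-3,4-dihydro-2H-chromene-6-carboxylic acid | CC(C)=C/C=C/[C@@]1(C)CCc2c(O)c(C(=O)O)c(C)c(CC=C(C)C)c2O1 | target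

**Step count**
Total steps: 6. Longest linear sequence: 5 (steps 1, 2, 3, 5, 6).

**Three steps most likely to fail**

Step 5 (the new oxocarbenium dienylation). It may give low enantioselectivity, lose the silane by protodesilylation, or re-ionise the tertiary dienyl ether of 13. The fallback sets out from 7, comes back at 13, and uses only known chemistry.
- Wittig olefination of 7 with ethyl (triphenylphosphoranylidene)acetate in toluene at reflux gives methyl 3-[(3E)-5-ethoxy-3-methyl-5-oxopent-3-en-1-yl]-2,4-dihydroxy-6-methyl-5-(3-methylbut-2-en-1-yl)benzoate F3.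
- An intramolecular oxa-Michael addition of the 4-OH, catalysed by a chiral bifunctional guanidine or cinchona-derived squaramide (a documented organocatalytic route to 2,2-disubstituted chromans, antipode chosen for 2R), gives methyl (2R)-2-(2-ethoxy-2-oxoethyl)-5-hydroxy-2,7-dimethyl-8-(3-methylbut-2-en-1-yl)-3,4-dihydro-2H-chromene-6-carboxylate F4.
- i-Bu2AlH in CH2Cl2 at −78 °C reduces only the unhindered aliphatic ester, to methyl (2R)-5-hydroxy-2,7-dimethyl-8-(3-methylbut-2-en-1-yl)-2-(2-oxoethyl)-3,4-dihydro-2H-chromene-6-carboxylate F5. This aldehyde is kept away from base to avoid retro-oxa-Michael opening.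
- Dehydrogenation with IBX in DMSO at 65 °C gives methyl (2R)-5-hydroxy-2,7-dimethyl-8-(3-methylbut-2-en-1-yl)-2-[(1E)-3-oxoprop-1-en-1-yl]-3,4-dihydro-2H-chromene-6-carboxylate F6.
- Wittig olefination of F6 with isopropylidenetriphenylphosphorane (Ph3P=CMe2, THF, −78 to 0 °C) forms the geometry-free trisubstituted alkene and delivers 13.

Step 1 (hydroarylation of 2). It may give C3/C5 mixtures, double alkylation or enone oligomers. The fallback sets out from 2, comes back at 3, and builds the arene with the side chain already in place.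
- Methyl acetoacetate and methyl crotonate are condensed (NaOMe, MeOH, reflux; Michael addition then Dieckmann closure) to methyl 6-methyl-2,4-dioxocyclohexane-1-carboxylate F1. It is racemic and enolised, and its sp3 centres are erased later.
- The carbon between its two ketones adds to 2 (Et3N cat., MeOH, 25 °C) to give methyl 6-methyl-2,4-dioxo-3-(3-oxobutyl)cyclohexane-1-carboxylate F2, with no regiochemical ambiguity.
- Dehydrogenation with DDQ in dioxane at reflux aromatises F2 to 3.

Step 3 (Stille coupling at a bromide flanked by OH and CH3). Oxidative addition may be sluggish or the prenyl group may transfer in the branched sense. The fallback sets out from 3 and comes back at 7, bypassing 5. It is the classical ortho C-alkylation of the phenoxide: 3 with 1-bromo-3-methylbut-2-ene in 10% aqueous KOH at 0 °C, where the only open ring carbon lies ortho to the 4-oxido group and the O-prenyl ether is the separable by-product. This fallback makes no new compound (F0).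

**Further compounds**
F1 | step 1 | methyl 6-methyl-2,4-dioxocyclohexane-1-carboxylate (racemic, enolised) | COC(=O)C1C(C)CC(=O)CC1=O
F2 | step 1 | methyl 6-methyl-2,4-dioxo-3-(3-oxobutyl)cyclohexane-1-carboxylate (racemic, enolised) | COC(=O)C1C(C)CC(=O)C(CCC(C)=O)C1=O
F0 | step 3 | none | none
F3 | step 5 | methyl 3-[(3E)-5-ethoxy-3-methyl-5-oxopent-3-en-1-yl]-2,4-dihydroxy-6-methyl-5-(3-methylbut-2-en-1-yl)benzoate | CCOC(=O)/C=C(\C)CCc1c(O)c(CC=C(C)C)c(C)c(C(=O)OC)c1O
F4 | step 5 | methyl (2R)-2-(2-ethoxy-2-oxoethyl)-5-hydroxy-2,7-dimethyl-8-(3-methylbut-2-en-1-yl)-3,4-dihydro-2H-chromene-6-carboxylate | CCOC(=O)C[C@@]1(C)CCc2c(O)c(C(=O)OC)c(C)c(CC=C(C)C)c2O1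
F5 | step 5 | methyl (2R)-5-hydroxy-2,7-dimethyl-8-(3-methylbut-2-en-1-yl)-2-(2-oxoethyl)-3,4-dihydro-2H-chromene-6-carboxylate | O=CC[C@@]1(C)CCc2c(O)c(C(=O)OC)c(C)c(CC=C(C)C)c2O1
F6 | step 5 | methyl (2R)-5-hydroxy-2,7-dimethyl-8-(3-methylbut-2-en-1-yl)-2-[(1E)-3-oxoprop-1-en-1-yl]-3,4-dihydro-2H-chromene-6-carboxylate | O=C/C=C/[C@@]1(C)CCc2c(O)c(C(=O)OC)c(C)c(CC=C(C)C)c2O1
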